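**Retrosynthetic overview** (benzofuran numbering O1, C2, C3, C3a, C4–C7, C7a; C8 is the CH2 beside the side-chain ketone)
- The target is taken back to its conjugated tautomer (C7=C7a and C3a=C4, C5H2); C7–H is set last by kinetic protonation of a silyl trienol ether.
- Key disconnection: that tautomer is unfolded to an acyclic keto enoate epoxide by cutting C7–C7a (Claisen) and O1–C2 (epoxide opening). Forward, one anionic cascade closes the carbocycle (C3a–C4–C5–C6–C7–C7a) first and the dihydrofuran (O1–C2–C3–C3a–C7a) last.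
- Enabling feature: C7a carries O1 and lies between C3a and the acyl-bearing C7, so the carbocycle is a masked 2-acylcyclohexane-1,3-dione whose other oxygen (on C4) is already a methyl enol ether. Acylating the C7 ketone enolate at C7a therefore creates an enolate oxygen that is O1 itself, five atoms from the epoxide carbon C2.
- The chain comes from a commercial (R)-hydroxy nitrile β-keto ester (C6) by iridium-catalysed allylic alkylation at C3a with a cinnamyl carbonate (C3), Grignard addition to the nitrile, O-methylation, carbonylation, cross-metathesis and Shi epoxidation (C2).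
- Ring order: carbocycle, then dihydrofuran, both in the key step; no ring is formed afterwards.

Key step: step 13

Remark: C7–H of the target is α to the ketone and allylic to the dienol ether; the conjugated tautomer is assumed to be the more stable one, so C7 is set last under kinetic control and the target is kept away from base and strong acid.

Step 1
Reactants: 1 tert-butyl (5R)-6-cyano-5-hydroxy-3-oxohexanoate
Product: 2 tert-butyl (5R)-5-[(tert-butyldimethylsilyl)oxy]-6-cyano-3-oxohexanoate
Conditions: TBSCl, imidazole, DMF, 0 → 20 °C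
Reagents that add atoms: tert-butyldimethylsilyl chloride, CC(C)(C)[Si](C)(C)Cl
Why: Imidazole-promoted silylation of the secondary alcohol should leave the stereocentre untouched and blocks lactonisation and alkoxide chemistry in all later base steps.

Step 2
Reactants: 2 silyl ether
Product: 3 methyl (5R)-5-[(tert-butyldimethylsilyl)oxy]-6-cyano-3-oxohexanoate
Conditions: MeOH (10 equiv), toluene, 110 °C, sealed tube
Reagents that add atoms: methanol, CO
Why: tert-Butyl β-keto esters lose tert-butanol on heating to an acylketene that methanol traps (thermal transacetoacetylation), which should give the methyl ester whose methoxide is the leaving group of the later Claisen step.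

Step 3
Reactants: 4 5-bromo-2-hydroxybenzaldehyde
Product: 5 5-bromo-2-[(triisopropylsilyl)oxy]benzaldehyde
Conditions: TIPSCl, imidazole, DMF, 20 °C
Reagents that add atoms: triisopropylsilyl chloride, CC(C)[Si](Cl)(C(C)C)C(C)C
Why: Phenol silylation; the bulky silyl ether should survive Grignard and alkoxide reagents and keeps the phenol from competing for the epoxide in step 13.

Step 4
Reactants: 5 silylated aldehyde
Product: 6 ethyl (2E)-3-{5-bromo-2-[(triisopropylsilyl)oxy]phenyl}prop-2-enoate
Conditions: (EtO)2P(O)CH2CO2Et, NaH, THF, 0 → 20 °C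
Reagents that add atoms: triethyl phosphonoacetate, CCOC(=O)CP(=O)(OCC)OCC
Why: Horner–Wadsworth–Emmons olefination of an aryl aldehyde with a stabilised phosphonate should give the (E)-enoate.

Step 5
Reactants: 6 cinnamate
Product: 7 (2E)-3-{5-bromo-2-[(triisopropylsilyl)oxy]phenyl}prop-2-en-1-ol
Conditions: iBu2AlH (2.2 equiv), CH2Cl2, −78 °C; aq. KNaC4H4O6
Reagents that add atoms: none
Why: 1,2-Reduction of the enoate by the aluminium hydride should give the allylic alcohol, with aryl bromide and silyl ether inert.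

Step 6
Reactants: 7 cinnamyl alcohol
Product: 8 (2E)-3-{5-bromo-2-[(triisopropylsilyl)oxy]phenyl}prop-2-en-1-yl methyl carbonate
Conditions: ClCO2Me, pyridine, CH2Cl2, 0 °C
Reagents that add atoms: methyl chloroformate, COC(=O)Cl
Why: Acylation of the primary alcohol gives the linear carbonate, the standard leaving group for iridium-catalysed allylic substitution.

Step 7
Reactants: 3 methyl β-keto ester; 8 cinnamyl carbonate
Product: 9 methyl (5R)-2-[(1R)-1-{5-bromo-2-[(triisopropylsilyl)oxy]phenyl}prop-2-en-1-yl]-5-[(tert-butyldimethylsilyl)oxy]-6-cyano-3-oxohexanoate (mixture of epimers at C2)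
Conditions: [Ir(cod)Cl]2 (2 mol%), O,O'-(1,1'-binaphthyl-2,2'-diyl)-N,N-bis(1-phenylethyl)phosphoramidite (4 mol%, the antipode that gives the (1R) product), TBD (8 mol%), THF, 20 °C
Reagents that add atoms: none
Why: Iridium-catalysed asymmetric allylic alkylation of the β-keto ester is branched-selective and forms the C3a–C3 bond; the phosphoramidite ligand sets the benzylic stereocentre (future C3), and the epimers at the α-carbon are of no consequence because that carbon becomes sp2.

Step 8
Reactants: 9 allylated β-keto ester nitrile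
Product: 11 methyl (5R)-2-[(1R)-1-{5-bromo-2-[(triisopropylsilyl)oxy]phenyl}prop-2-en-1-yl]-5-[(tert-butyldimethylsilyl)oxy]-3,7-dioxo-9-phenylnonanoate, via ketimine 10 (not isolated)
Conditions: PhCH2CH2MgBr (3.2 equiv), Et2O/toluene, 0 → 40 °C; aq. NH4Cl, then 1 M aq. HCl, 0 °C
Reagents that add atoms: 2-phenylethylmagnesium bromide, Br[Mg]CCc1ccccc1; water, O
Why: The first equivalent turns the β-keto ester into its magnesium enolate, which protects both carbonyl groups, a further equivalent adds to the nitrile (Grignard addition to a nitrile), and mild aqueous acid hydrolysis of ketimine 10 (water supplies the ketone oxygen, nitrogen leaves as ammonium chloride) should give the ketone while the aryl bromide stays inert.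

Step 9
Reactants: 11 diketo ester
Product: 12 methyl (2E,5S)-2-[(1S)-1-{5-bromo-2-[(triisopropylsilyl)oxy]phenyl}prop-2-en-1-yl]-5-[(tert-butyldimethylsilyl)oxy]-3-methoxy-7-oxo-9-phenylnon-2-enoate
Conditions: Cs2CO3, Me2SO4, DMF, 0 → 20 °C
Reagents that add atoms: dimethyl sulfate, COS(=O)(=O)OC
Why: O-Alkylation of the caesium enolate of an α-substituted β-keto ester by a hard electrophile in DMF (C-methylation would have to build a quaternary centre) should lock the C4 oxygen as the methyl enol ether and close the 1,5-diketone aldol pathway; 12 is drawn as the (E)-isomer that can cyclise, and any (Z)-isomer is expected to equilibrate under the alkoxide conditions of step 13.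

Step 10
Reactants: 12 aryl bromide
Product: 13 methyl (2E,5S)-5-[(tert-butyldimethylsilyl)oxy]-3-methoxy-2-[(1S)-1-{5-(methoxycarbonyl)-2-[(triisopropylsilyl)oxy]phenyl}prop-2-en-1-yl]-7-oxo-9-phenylnon-2-enoate
Conditions: Pd(OAc)2 (5 mol%), Xantphos (6 mol%), CO (1 atm), MeOH, Et3N, DMF, 70 °C
Reagents that add atoms: carbon monoxide, [C-]#[O+]; methanol, CO
Why: Palladium-catalysed methoxycarbonylation of the aryl bromide installs the benzoate only after the Grignard step, which a methyl benzoate would not have survived.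

Step 11
Reactants: 13 terminal alkene
Product: 14 methyl (2E,5S)-5-[(tert-butyldimethylsilyl)oxy]-3-methoxy-2-[(1S)-1-{5-(methoxycarbonyl)-2-[(triisopropylsilyl)oxy]phenyl}-3-methylbut-2-en-1-yl]-7-oxo-9-phenylnon-2-enoate
Conditions: second-generation Hoveyda–Grubbs catalyst RuCl2(H2IMes)(=CH–C6H4-2-OiPr) (10 mol%), 2-methyl-2-butene (excess), CH2Cl2, 40 °C
Reagents that add atoms: 2-methyl-2-butene, CC=C(C)C
Why: Olefin cross-metathesis exchanges the terminal methylene for an isopropylidene group with loss of propene, and the tetrasubstituted push–pull alkene should not engage the ruthenium carbene.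

Step 12
Reactants: 14 trisubstituted alkene
Product: 15 methyl (2E,5S)-5-[(tert-butyldimethylsilyl)oxy]-2-[(S)-[(2S)-3,3-dimethyloxiran-2-yl]{5-(methoxycarbonyl)-2-[(triisopropylsilyl)oxy]phenyl}methyl]-3-methoxy-7-oxo-9-phenylnon-2-enoate
Conditions: L-fructose-derived antipode of the Shi ketone (0.3 equiv), Oxone (2KHSO5·KHSO4·K2SO4), K2CO3, Bu4NHSO4, MeCN/dimethoxymethane/aq. Na2B4O7 buffer (pH 10.5), 0 °C
Reagents that add atoms: potassium peroxymonosulfate, [K+].[O-]S(=O)(=O)OO
Why: Shi asymmetric epoxidation: the chiral dioxirane should attack the electron-rich trisubstituted alkene faster than the tetrasubstituted β-methoxy acrylate and set C2 as (S) through the spiro transition state (reagent control over the adjacent C3 centre); it is run before the β-diketone exists, because an enolisable 1,3-dicarbonyl would be hydroxylated by the dioxirane.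

Step 13
Reactants: 15 acyclic keto enoate epoxide
Product: 17 methyl 3-[(2R,3S,6S)-6-[(tert-butyldimethylsilyl)oxy]-2-(2-hydroxypropan-2-yl)-4-methoxy-7-(3-phenylpropanoyl)-2,3,5,6-tetrahydro-1-benzofuran-3-yl]-4-[(triisopropylsilyl)oxy]benzoate, via potassium enolate 16 (not isolated)
Conditions: KOtBu (1.2 equiv), THF/t-BuOH (5:1), −40 → 20 °C; AcOH, −40 °C
Reagents that add atoms: none
Why: tert-Butoxide reversibly enolises the ketone, and only the C7 enolate can reach the methyl ester: its attack on C7a with loss of methoxide (intramolecular Claisen condensation, the Dieckmann-type closure of a δ-keto ester to a cyclohexane-1,3-dione; 6-exo-trig addition–elimination at the ester carbonyl) closes the carbocycle as the chelated potassium β-diketonate 16. The enolate oxygen on C7a then opens the neighbouring trisubstituted epoxide at its less substituted carbon C2 (5-exo-tet, SN2), which closes the dihydrofuran as the last ring and frees the tertiary alkoxide; the closest known reaction is the base-mediated cyclisation of epoxidised prenyl phenols and 2-prenyl-1,3-diones to 2-(2-hydroxypropan-2-yl)dihydrofurans. The only stereocentre formed is C2, by inversion of the (S)-epoxide from step 12, so the 2,3-cis relationship follows from the configurations of C3 and of the epoxide; C3 and C6 are carried through unchanged and C7 is sp2 in 17. The step needs C-acylation at C7a instead of aldol chemistry, and it needs O1 and not the C4 oxygen to cyclise: the C4 oxygen is locked as the methyl enol ether, the C8 enolate could only close an eight-membered ring, the phenol is silylated, and basic conditions direct the oxygen to the less hindered epoxide carbon (5-exo, not 6-endo). A (Z)-isomer of 15 should be drawn into the same product, because alkoxide adds reversibly to C4 and equilibrates the enoate geometry. The methanol set free reprotonates the alkoxide, so little more than one equivalent of base is needed and 17 is not left with excess strong base.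

Step 14
Reactants: 17 bis-silyl ether of the conjugated tautomer
Product: 18 methyl 4-hydroxy-3-[(2R,3S,6S)-6-hydroxy-2-(2-hydroxypropan-2-yl)-4-methoxy-7-(3-phenylpropanoyl)-2,3,5,6-tetrahydro-1-benzofuran-3-yl]benzoate
Conditions: Bu4NF/AcOH (1:1, 4 equiv), THF, 20 → 40 °C
Reagents that add atoms: none
Why: Buffered fluoride cleaves the alkyl and aryl silyl ethers at the stage of the robust conjugated dienone, and no stereocentre is touched.

Step 15
Reactants: 18 conjugated tautomer (triol)
Product: 20 methyl 4-hydroxy-3-[(2R,3S,6S,7S)-6-hydroxy-2-(2-hydroxypropan-2-yl)-4-methoxy-7-(3-phenylpropanoyl)-2,3,6,7-tetrahydro-1-benzofuran-3-yl]benzoate, via silyl trienol ether 19 (not isolated)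
Conditions: TMSOTf (6 equiv), Et3N (8 equiv), CH2Cl2, −20 → 20 °C; evaporate; Bu4NF/AcOH (1:1.5), THF, −78 → −20 °C; pH 7 buffer
Reagents that add atoms: none
Why: Silyl triflate and amine should silylate the three hydroxyl groups and, under equilibrating conditions, turn the vinylogous-ester ketone into the linearly conjugated trienol silyl ether 19 by loss of a C5 proton (as enones give their extended dienol ethers); fluoride with acetic acid then releases the extended enolate, which is protonated kinetically at its α-carbon C7 on the face opposite the C6 silyloxy group (deconjugative protonation), setting C7 as (S) with the acyl group cis to the C6 oxygen while all silyl groups are lost.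

**Compound list**
1 | tert-butyl (5R)-6-cyano-5-hydroxy-3-oxohexanoate | CC(C)(C)OC(=O)CC(=O)C[C@H](O)CC#N | starting material
2 | tert-butyl (5R)-5-[(tert-butyldimethylsilyl)oxy]-6-cyano-3-oxohexanoate | CC(C)(C)OC(=O)CC(=O)C[C@H](O[Si](C)(C)C(C)(C)C)CC#N | intermediate
3 | methyl (5R)-5-[(tert-butyldimethylsilyl)oxy]-6-cyano-3-oxohexanoate | COC(=O)CC(=O)C[C@H](O[Si](C)(C)C(C)(C)C)CC#N | intermediate
4 | 5-bromo-2-hydroxybenzaldehyde | O=Cc1cc(Br)ccc1O | starting material
5 | 5-bromo-2-[(triisopropylsilyl)oxy]benzaldehyde | O=Cc1cc(Br)ccc1O[Si](C(C)C)(C(C)C)C(C)C | intermediate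
6 | ethyl (2E)-3-{5-bromo-2-[(triisopropylsilyl)oxy]phenyl}prop-2-enoate | CCOC(=O)/C=C/c1cc(Br)ccc1O[Si](C(C)C)(C(C)C)C(C)C | intermediate
7 | (2E)-3-{5-bromo-2-[(triisopropylsilyl)oxy]phenyl}prop-2-en-1-ol | OC/C=C/c1cc(Br)ccc1O[Si](C(C)C)(C(C)C)C(C)C | intermediate
8 | (2E)-3-{5-bromo-2-[(triisopropylsilyl)oxy]phenyl}prop-2-en-1-yl methyl carbonate | COC(=O)OC/C=C/c1cc(Br)ccc1O[Si](C(C)C)(C(C)C)C(C)C | intermediate
9 | methyl (5R)-2-[(1R)-1-{5-bromo-2-[(triisopropylsilyl)oxy]phenyl}prop-2-en-1-yl]-5-[(tert-butyldimethylsilyl)oxy]-6-cyano-3-oxohexanoate (epimers at C2) | COC(=O)C([C@@H](C=C)c1cc(Br)ccc1O[Si](C(C)C)(C(C)C)C(C)C)C(=O)C[C@H](O[Si](C)(C)C(C)(C)C)CC#N | intermediate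
10 | methyl (5R)-2-[(1R)-1-{5-bromo-2-[(triisopropylsilyl)oxy]phenyl}prop-2-en-1-yl]-5-[(tert-butyldimethylsilyl)oxy]-7-imino-3-oxo-9-phenylnonanoate (ketimine) | COC(=O)C([C@@H](C=C)c1cc(Br)ccc1O[Si](C(C)C)(C(C)C)C(C)C)C(=O)C[C@H](O[Si](C)(C)C(C)(C)C)CC(=N)CCc1ccccc1 | intermediate
11 | methyl (5R)-2-[(1R)-1-{5-bromo-2-[(triisopropylsilyl)oxy]phenyl}prop-2-en-1-yl]-5-[(tert-butyldimethylsilyl)oxy]-3,7-dioxo-9-phenylnonanoate (epimers at C2) | COC(=O)C([C@@H](C=C)c1cc(Br)ccc1O[Si](C(C)C)(C(C)C)C(C)C)C(=O)C[C@H](O[Si](C)(C)C(C)(C)C)CC(=O)CCc1ccccc1 | intermediate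
12 | methyl (2E,5S)-2-[(1S)-1-{5-bromo-2-[(triisopropylsilyl)oxy]phenyl}prop-2-en-1-yl]-5-[(tert-butyldimethylsilyl)oxy]-3-methoxy-7-oxo-9-phenylnon-2-enoate | COC(=O)/C([C@@H](C=C)c1cc(Br)ccc1O[Si](C(C)C)(C(C)C)C(C)C)=C(/OC)C[C@H](O[Si](C)(C)C(C)(C)C)CC(=O)CCc1ccccc1 | intermediate
13 | methyl (2E,5S)-5-[(tert-butyldimethylsilyl)oxy]-3-methoxy-2-[(1S)-1-{5-(methoxycarbonyl)-2-[(triisopropylsilyl)oxy]phenyl}prop-2-en-1-yl]-7-oxo-9-phenylnon-2-enoate | COC(=O)/C([C@@H](C=C)c1cc(C(=O)OC)ccc1O[Si](C(C)C)(C(C)C)C(C)C)=C(/OC)C[C@H](O[Si](C)(C)C(C)(C)C)CC(=O)CCc1ccccc1 | intermediate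
14 | methyl (2E,5S)-5-[(tert-butyldimethylsilyl)oxy]-3-methoxy-2-[(1S)-1-{5-(methoxycarbonyl)-2-[(triisopropylsilyl)oxy]phenyl}-3-methylbut-2-en-1-yl]-7-oxo-9-phenylnon-2-enoate | COC(=O)/C([C@@H](C=C(C)C)c1cc(C(=O)OC)ccc1O[Si](C(C)C)(C(C)C)C(C)C)=C(/OC)C[C@H](O[Si](C)(C)C(C)(C)C)CC(=O)CCc1ccccc1 | intermediate
15 | methyl (2E,5S)-5-[(tert-butyldimethylsilyl)oxy]-2-[(S)-[(2S)-3,3-dimethyloxiran-2-yl]{5-(methoxycarbonyl)-2-[(triisopropylsilyl)oxy]phenyl}methyl]-3-methoxy-7-oxo-9-phenylnon-2-enoate | COC(=O)/C([C@@H]([C@@H]1OC1(C)C)c1cc(C(=O)OC)ccc1O[Si](C(C)C)(C(C)C)C(C)C)=C(/OC)C[C@H](O[Si](C)(C)C(C)(C)C)CC(=O)CCc1ccccc1 | intermediate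
16 | potassium (3S)-3-[(tert-butyldimethylsilyl)oxy]-6-[(S)-[(2S)-3,3-dimethyloxiran-2-yl]{5-(methoxycarbonyl)-2-[(triisopropylsilyl)oxy]phenyl}methyl]-5-methoxy-2-(3-phenylpropanoyl)cyclohexa-1,5-dien-1-olate | [K+].[O-]C1=C(C(=O)CCc2ccccc2)[C@@H](O[Si](C)(C)C(C)(C)C)CC(OC)=C1[C@@H]([C@@H]1OC1(C)C)c1cc(C(=O)OC)ccc1O[Si](C(C)C)(C(C)C)C(C)C | intermediate
17 | methyl 3-[(2R,3S,6S)-6-[(tert-butyldimethylsilyl)oxy]-2-(2-hydroxypropan-2-yl)-4-methoxy-7-(3-phenylpropanoyl)-2,3,5,6-tetrahydro-1-benzofuran-3-yl]-4-[(triisopropylsilyl)oxy]benzoate | COC(=O)c1ccc(O[Si](C(C)C)(C(C)C)C(C)C)c([C@H]2C3=C(OC)C[C@H](O[Si](C)(C)C(C)(C)C)C(C(=O)CCc4ccccc4)=C3O[C@H]2C(C)(C)O)c1 | intermediate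
18 | methyl 4-hydroxy-3-[(2R,3S,6S)-6-hydroxy-2-(2-hydroxypropan-2-yl)-4-methoxy-7-(3-phenylpropanoyl)-2,3,5,6-tetrahydro-1-benzofuran-3-yl]benzoate | COC(=O)c1ccc(O)c([C@H]2C3=C(OC)C[C@H](O)C(C(=O)CCc4ccccc4)=C3O[C@H]2C(C)(C)O)c1 | intermediate
19 | methyl 3-[(2R,3S,6S)-4-methoxy-7-[3-phenyl-1-(trimethylsilyloxy)propylidene]-6-(trimethylsilyloxy)-2-[2-(trimethylsilyloxy)propan-2-yl]-2,3,6,7-tetrahydro-1-benzofuran-3-yl]-4-(trimethylsilyloxy)benzoate (enol ether geometry not defined) | COC(=O)c1ccc(O[Si](C)(C)C)c([C@H]2C3=C(O[C@H]2C(C)(C)O[Si](C)(C)C)C(=C(O[Si](C)(C)C)CCc4ccccc4)[C@@H](O[Si](C)(C)C)C=C3OC)c1 | intermediate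
20 | methyl 4-hydroxy-3-[(2R,3S,6S,7S)-6-hydroxy-2-(2-hydroxypropan-2-yl)-4-methoxy-7-(3-phenylpropanoyl)-2,3,6,7-tetrahydro-1-benzofuran-3-yl]benzoate | COC(=O)c1ccc(O)c([C@H]2C3=C(O[C@H]2C(C)(C)O)[C@@H](C(=O)CCc4ccccc4)[C@@H](O)C=C3OC)c1 | target

**Step count and risks**

Total: 15 steps. Longest linear sequence: 13 steps (from 4 through steps 3–6 and 7–15; 11 steps from 1).

Step 13 is the most likely to fail. The C7 enolate, or the β-diketonate formed from it, may lose the C6 silyloxy group by β-elimination and aromatise the new ring before or after the Claisen closure. The C8 enolate may add to C4 with loss of methoxide, or the enolate oxygen may open the epoxide at the tertiary carbon. The fallback separates the two ring closures and sets out from 14. 14 is cyclised alone with LiN(SiMe3)2 in THF at −78 °C, where β-elimination is slow, to the enolised monocyclic β-diketone methyl 3-[(1S)-1-[(4S)-4-[(tert-butyldimethylsilyl)oxy]-6-hydroxy-2-methoxy-5-(3-phenylpropanoyl)cyclohexa-1,5-dien-1-yl]-3-methylbut-2-en-1-yl]-4-[(triisopropylsilyl)oxy]benzoate F1. Its enol is masked with pivaloyl chloride, Et3N and DMAP as the enol pivalate F2 (drawn as the ring enol ester; the exocyclic regioisomer would serve equally). The Shi epoxidation of step 12 is then run on F2 to give the epoxy enol pivalate F3. K2CO3 in MeOH removes the pivaloyl group, and the released enolate opens the epoxide in the same flask, which returns the route at 17.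

Step 15 is the second. Silylation may remove a proton from C8 and give the cross-conjugated enol ether, the silyl triflate may ionise the allylic C6 silyl ether, and protonation may occur at C5 or on the wrong face of C7, which returns 18 or gives the C7 epimer. The fallback sets out from 18 and uses the classical base-mediated deconjugation of enones. Excess KOtBu in THF/t-BuOH at −20 °C converts 18 into the fully delocalised tetrapotassium extended enolate F4, in which the C6 oxygen is an alkoxide and cannot leave. Inverse addition to cold AcOH in THF protonates the enolate at C7 and returns the route at 20.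

Step 8 is the third. The Grignard reagent may deprotonate the carbon α to the nitrile, after which the silyloxy group is lost, or the addition may stall on the magnesium enolate. The fallback sets out from 9 and avoids addition to a nitrile. 9 is O-methylated as in step 9 (Cs2CO3, Me2SO4, DMF) to the enoate nitrile methyl (2E,5R)-2-[(1S)-1-{5-bromo-2-[(triisopropylsilyl)oxy]phenyl}prop-2-en-1-yl]-5-[(tert-butyldimethylsilyl)oxy]-6-cyano-3-methoxyhex-2-enoate F5. iBu2AlH in toluene at −78 °C reduces the nitrile to the aldehyde F6, PhCH2CH2MgBr at −78 °C adds to the aldehyde alone to give the secondary alcohol F7, and Dess–Martin periodinane oxidises it to the ketone, which returns the route at 12.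

Further compounds
F1 | step 13 | methyl 3-[(1S)-1-[(4S)-4-[(tert-butyldimethylsilyl)oxy]-6-hydroxy-2-methoxy-5-(3-phenylpropanoyl)cyclohexa-1,5-dien-1-yl]-3-methylbut-2-en-1-yl]-4-[(triisopropylsilyl)oxy]benzoate | OC1=C(C(=O)CCc2ccccc2)[C@@H](O[Si](C)(C)C(C)(C)C)CC(OC)=C1[C@@H](C=C(C)C)c1cc(C(=O)OC)ccc1O[Si](C(C)C)(C(C)C)C(C)C
F2 | step 13 | methyl 3-[(1S)-1-[(4S)-4-[(tert-butyldimethylsilyl)oxy]-6-[(2,2-dimethylpropanoyl)oxy]-2-methoxy-5-(3-phenylpropanoyl)cyclohexa-1,5-dien-1-yl]-3-methylbut-2-en-1-yl]-4-[(triisopropylsilyl)oxy]benzoate | CC(C)(C)C(=O)OC1=C(C(=O)CCc2ccccc2)[C@@H](O[Si](C)(C)C(C)(C)C)CC(OC)=C1[C@@H](C=C(C)C)c1cc(C(=O)OC)ccc1O[Si](C(C)C)(C(C)C)C(C)C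
F3 | step 13 | methyl 3-[(S)-[(4S)-4-[(tert-butyldimethylsilyl)oxy]-6-[(2,2-dimethylpropanoyl)oxy]-2-methoxy-5-(3-phenylpropanoyl)cyclohexa-1,5-dien-1-yl][(2S)-3,3-dimethyloxiran-2-yl]methyl]-4-[(triisopropylsilyl)oxy]benzoate | CC(C)(C)C(=O)OC1=C(C(=O)CCc2ccccc2)[C@@H](O[Si](C)(C)C(C)(C)C)CC(OC)=C1[C@@H]([C@@H]2OC2(C)C)c1cc(C(=O)OC)ccc1O[Si](C(C)C)(C(C)C)C(C)C
F4 | step 15 | tetrapotassium salt of the extended enolate of 18 (phenolate, C6 alkoxide, tertiary alkoxide, trienolate) | [K+].[K+].[K+].[K+].COC(=O)c1ccc([O-])c([C@H]2C3=C(O[C@H]2C(C)(C)[O-])C(=C([O-])CCc4ccccc4)[C@@H]([O-])C=C3OC)c1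
F5 | step 8 | methyl (2E,5R)-2-[(1S)-1-{5-bromo-2-[(triisopropylsilyl)oxy]phenyl}prop-2-en-1-yl]-5-[(tert-butyldimethylsilyl)oxy]-6-cyano-3-methoxyhex-2-enoate | COC(=O)/C([C@@H](C=C)c1cc(Br)ccc1O[Si](C(C)C)(C(C)C)C(C)C)=C(/OC)C[C@H](O[Si](C)(C)C(C)(C)C)CC#N
F6 | step 8 | methyl (2E,5S)-2-[(1S)-1-{5-bromo-2-[(triisopropylsilyl)oxy]phenyl}prop-2-en-1-yl]-5-[(tert-butyldimethylsilyl)oxy]-3-methoxy-7-oxohept-2-enoate | COC(=O)/C([C@@H](C=C)c1cc(Br)ccc1O[Si](C(C)C)(C(C)C)C(C)C)=C(/OC)C[C@H](O[Si](C)(C)C(C)(C)C)CC=O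
F7 | step 8 | methyl (2E,5R)-2-[(1S)-1-{5-bromo-2-[(triisopropylsilyl)oxy]phenyl}prop-2-en-1-yl]-5-[(tert-butyldimethylsilyl)oxy]-7-hydroxy-3-methoxy-9-phenylnon-2-enoate (epimers at C7) | COC(=O)/C([C@@H](C=C)c1cc(Br)ccc1O[Si](C(C)C)(C(C)C)C(C)C)=C(/OC)C[C@H](O[Si](C)(C)C(C)(C)C)CC(O)CCc1ccccc1
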